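**Strategy**

The cyclohexane is cut into a four-carbon diene and a two-carbon allene. The exocyclic isopropylidene on the ring carbon next to the CH that bears the propanal chain is read as the surviving π bond of a 1,1-dimethylallene, and the quaternary ring carbon (CH3, CH2OAr) as the fully substituted terminus of a (Z)-diene, so the hindered neopentyl coumarinyl ether is made beforehand as an easy allylic ether. One enantioselective Diels–Alder reaction of diene ether 6 with allenoyl imide 14 then forms both ring bonds, the quaternary and the adjacent tertiary stereocentre and the isopropylidene; a hydroxyl-directed hydrogenation sets the third stereocentre, and methylenation–hydroformylation completes the aldehyde chain.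

Key step: step 7

Remark: the absolute sense of induction in step 7 is assigned from the square-planar chelate model of bis(oxazoline)copper–imide complexes; should the antipode form, the (R,R) ligand would be used instead.

**Route**

Step 1
Reactants: 1 2,3-dimethylmaleic anhydride
Product: 2 3,4-dimethylfuran-2(5H)-one
Conditions: NaBH4, THF, 0 °C to rt; then aq. HCl
Reagents that add atoms: none
Why: Hydride reduction of one carbonyl of the symmetrical anhydride and lactonisation on acidification should give the butenolide, whose ring fixes the cis relationship of the two carbon substituents on the tetrasubstituted alkene.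

Step 2
Reactants: 2 3,4-dimethylfuran-2(5H)-one
Product: 4 (2Z)-2,3-dimethylpenta-2,4-dien-1-ol, via 3,4-dimethyl-2,5-dihydrofuran-2-ol 3 (not isolated)
Conditions: i-Bu2AlH (1.1 equiv), CH2Cl2, −78 °C; then Ph3P=CH2 (from Ph3PCH3Br and KN(SiMe3)2, 3 equiv), THF, −78 °C to rt
Reagents that add atoms: methylenetriphenylphosphorane, C=P(c1ccccc1)(c1ccccc1)c1ccccc1
Why: Partial reduction of the lactone to the lactol (held as its aluminium alkoxide) and Wittig methylenation of the ring-opened (Z)-hydroxy enal in the same flask should give the dienol with the alkene geometry inherited from the ring, and immediate olefination avoids dehydration of the lactol to 3,4-dimethylfuran.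

Step 3
Reactants: 4 (2Z)-2,3-dimethylpenta-2,4-dien-1-ol; 5 isofraxidin (7-hydroxy-6,8-dimethoxy-2H-chromen-2-one)
Product: 6 7-{[(2Z)-2,3-dimethylpenta-2,4-dien-1-yl]oxy}-6,8-dimethoxy-2H-chromen-2-one
Conditions: PPh3, diisopropyl azodicarboxylate, THF, 0 °C to rt
Reagents that add atoms: none
Why: Mitsunobu etherification of the acidic phenol with the unhindered primary allylic alcohol (SN2 at CH2) should form the aryl ether without disturbing the diene geometry.

Step 4
Reactants: 7 isobutyryl chloride; 8 ethyl (triphenylphosphoranylidene)acetate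
Product: 10 ethyl 4-methylpenta-2,3-dienoate, via dimethylketene 9 (not isolated)
Conditions: Et3N, CH2Cl2, 0 °C to rt
Reagents that add atoms: none
Why: Triethylamine dehydrochlorinates the acid chloride to dimethylketene, and Wittig olefination of the ketene carbonyl by the stabilised ylide should give the γ,γ-dimethyl allenoate.

Step 5
Reactants: 10 ethyl 4-methylpenta-2,3-dienoate
Product: 11 4-methylpenta-2,3-dienoic acid
Conditions: LiOH, THF/H2O, 0 °C; then aq. HCl
Reagents that add atoms: lithium hydroxide, [Li+].[OH-]
Why: Saponification at 0 °C should give the allenic acid, the γ,γ-dimethyl substitution slowing base-mediated isomerisation of the allene.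

Step 6
Reactants: 11 4-methylpenta-2,3-dienoic acid; 12 1,3-oxazolidin-2-one
Product: 14 3-(4-methylpenta-2,3-dienoyl)-1,3-oxazolidin-2-one, via pivalic 4-methylpenta-2,3-dienoic anhydride 13 (not isolated)
Conditions: t-BuCOCl, Et3N, THF, −20 °C; then 12, LiCl, −20 °C to rt
Reagents that add atoms: none
Why: N-Acylation through the mixed pivalic anhydride with LiCl/Et3N avoids an allenoyl chloride and strong base, either of which would isomerise the allene.

Step 7
Reactants: 6 7-{[(2Z)-2,3-dimethylpenta-2,4-dien-1-yl]oxy}-6,8-dimethoxy-2H-chromen-2-one; 14 3-(4-methylpenta-2,3-dienoyl)-1,3-oxazolidin-2-one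
Product: 15 3-{[(1S,2R)-2-{[(6,8-dimethoxy-2-oxo-2H-chromen-7-yl)oxy]methyl}-2,3-dimethyl-6-(propan-2-ylidene)cyclohex-3-en-1-yl]carbonyl}-1,3-oxazolidin-2-one
Conditions: [Cu((S,S)-t-Bu-box)](SbF6)2 (10 mol %, preformed from CuCl2, AgSbF6 and 2,2'-(propane-2,2-diyl)bis[(4S)-4-tert-butyl-4,5-dihydro-1,3-oxazole]), 4 Å molecular sieves, CH2Cl2, −20 °C to rt
Reagents that add atoms: none
Why: Chelation of both imide carbonyls of 14 to the square-planar divalent copper centre lowers the LUMO of the allene π bond conjugated with the carbonyl, and the s-cis diene 6 adds across it in a concerted but asynchronous [4+2] cycloaddition in which the bond from the unsubstituted diene CH2 to the central allene carbon leads and the bond from the fully substituted diene carbon to the α-carbon follows, leaving the second allene π bond as the exocyclic isopropylidene. The closest known reaction type is the bis(oxazoline)copper-catalysed enantioselective Diels–Alder reaction of N-acyloxazolidinones, combined with the known behaviour of allenic acid derivatives as dienophiles at their α,β-bond, including additions to dienes with a fully substituted terminus. The cyclohexene ring is closed by intermolecular cycloaddition, suprafacial on both partners, not by cyclisation of a chain. The configuration of the ring CH bearing the acyl group is set by the catalyst, since with the imide s-cis in the chelate the tert-butyl group of the (S,S) ligand covers the si face of the α-carbon and the diene adds to the re face; the configuration of the new quaternary carbon follows from the endo orientation of the acyl group together with the (2Z) geometry of 6, which places CH3 outside and CH2OAr inside and hence CH3 cis and CH2OAr trans to the acyl group. Regioselectivity (substituted terminus to the α-carbon) is secured by the large HOMO coefficient at the remote CH2 terminus, the large LUMO coefficient at the central allene carbon and the smaller steric demand of that pairing, and site selectivity for the α,β over the β,γ bond by conjugation with the chelated carbonyl. The step needs endo selectivity and survival of the allylic aryl ether, which the mild catalytic Lewis acid at low temperature, the blocked ortho positions of the coumarin ether and the small CH2 terminus facing the inward-pointing allene methyl group should provide.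

Step 8
Reactants: 15 the cycloadduct imide
Product: 16 [(1S,2R)-2-{[(6,8-dimethoxy-2-oxo-2H-chromen-7-yl)oxy]methyl}-2,3-dimethyl-6-(propan-2-ylidene)cyclohex-3-en-1-yl]methanol
Conditions: NaBH4, THF/H2O (4:1), 0 °C to rt
Reagents that add atoms: none
Why: The exocyclic imide carbonyl is far more electrophilic than the coumarin lactone, so borohydride in wet THF should cleave the N-acyloxazolidinone reductively to the primary alcohol under near-neutral conditions that do not epimerise the adjacent stereocentre.

Step 9
Reactants: 16 the cyclohexenyl methanol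
Product: 17 [(1S,2S,3S)-2-{[(6,8-dimethoxy-2-oxo-2H-chromen-7-yl)oxy]methyl}-2,3-dimethyl-6-(propan-2-ylidene)cyclohexyl]methanol
Conditions: [Rh(nbd)(dppb)]BF4 (10 mol %), H2 (30 bar), CH2Cl2, rt
Reagents that add atoms: none
Why: In this hydroxyl-directed homogeneous hydrogenation, allylic 1,3-strain with the isopropylidene holds CH2OH axial over the ring alkene, so rhodium bound to it should deliver H2 to the face cis to CH2OH and anti to the pseudoaxial CH2OAr, setting the methyl-bearing stereocentre with its methyl trans to the quaternary CH3, while the tetrasubstituted alkene and the coumarin are not directed and should react much more slowly.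

Step 10
Reactants: 17 the saturated alcohol
Product: 18 (1S,2S,3S)-2-{[(6,8-dimethoxy-2-oxo-2H-chromen-7-yl)oxy]methyl}-2,3-dimethyl-6-(propan-2-ylidene)cyclohexane-1-carbaldehyde
Conditions: Dess–Martin periodinane, NaHCO3, CH2Cl2, 0 °C to rt
Reagents that add atoms: none
Why: Dess–Martin oxidation under buffered, non-basic conditions should give the aldehyde without epimerising its α-stereocentre or touching the isopropylidene and the coumarin.

Step 11
Reactants: 18 the aldehyde
Product: 19 7-{[(1S,2S,6S)-2-ethenyl-1,6-dimethyl-3-(propan-2-ylidene)cyclohexyl]methoxy}-6,8-dimethoxy-2H-chromen-2-one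
Conditions: Ph3P=CH2 (from Ph3PCH3Br and KN(SiMe3)2, 1.3 equiv), THF, −78 to 0 °C
Reagents that add atoms: methylenetriphenylphosphorane, C=P(c1ccccc1)(c1ccccc1)c1ccccc1
Why: Wittig methylenation with a salt-free ylide at low temperature should convert the hindered aldehyde into the vinyl group faster than it enolises, so the adjacent stereocentre is retained and the coumarin is not attacked.

Step 12
Reactants: 19 the vinyl compound
Product: 20 3-[(1S,2S,3S)-2-{[(6,8-dimethoxy-2-oxo-2H-chromen-7-yl)oxy]methyl}-2,3-dimethyl-6-(propan-2-ylidene)cyclohexyl]propanal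
Conditions: Rh(acac)(CO)2 (2 mol %), Xantphos (4 mol %), CO/H2 (1:1, 10 bar), toluene, 70 °C
Reagents that add atoms: carbon monoxide, [C-]#[O+]
Why: Linear-selective rhodium–Xantphos hydroformylation should add the formyl group to the terminal carbon of the α-branched vinyl group and so complete the propanal chain, the tetrasubstituted isopropylidene and the conjugated coumarin alkene being too hindered or too electron-poor to react.

**Compound list**

1 | 2,3-dimethylmaleic anhydride | CC1=C(C)C(=O)OC1=O | starting material
2 | 3,4-dimethylfuran-2(5H)-one | CC1=C(C)C(=O)OC1 | intermediate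
3 | 3,4-dimethyl-2,5-dihydrofuran-2-ol | CC1=C(C)C(O)OC1 | intermediate
4 | (2Z)-2,3-dimethylpenta-2,4-dien-1-ol | OC/C(C)=C(\C=C)C | intermediate
5 | isofraxidin (7-hydroxy-6,8-dimethoxy-2H-chromen-2-one) | COc1cc2ccc(=O)oc2c(OC)c1O | starting material
6 | 7-{[(2Z)-2,3-dimethylpenta-2,4-dien-1-yl]oxy}-6,8-dimethoxy-2H-chromen-2-one | COc1cc2ccc(=O)oc2c(OC)c1OC/C(C)=C(\C=C)C | intermediate
7 | isobutyryl chloride | CC(C)C(Cl)=O | starting material
8 | ethyl (triphenylphosphoranylidene)acetate | CCOC(=O)C=P(c1ccccc1)(c1ccccc1)c1ccccc1 | starting material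
9 | dimethylketene | CC(C)=C=O | intermediate
10 | ethyl 4-methylpenta-2,3-dienoate | CCOC(=O)C=C=C(C)C | intermediate
11 | 4-methylpenta-2,3-dienoic acid | CC(C)=C=CC(=O)O | intermediate
12 | 1,3-oxazolidin-2-one | O=C1NCCO1 | starting material
13 | pivalic 4-methylpenta-2,3-dienoic anhydride | CC(C)=C=CC(=O)OC(=O)C(C)(C)C | intermediate
14 | 3-(4-methylpenta-2,3-dienoyl)-1,3-oxazolidin-2-one | CC(C)=C=CC(=O)N1CCOC1=O | intermediate
15 | 3-{[(1S,2R)-2-{[(6,8-dimethoxy-2-oxo-2H-chromen-7-yl)oxy]methyl}-2,3-dimethyl-6-(propan-2-ylidene)cyclohex-3-en-1-yl]carbonyl}-1,3-oxazolidin-2-one | COc1cc2ccc(=O)oc2c(OC)c1OC[C@@]1(C)C(C)=CCC(=C(C)C)[C@@H]1C(=O)N3CCOC3=O | intermediate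
16 | [(1S,2R)-2-{[(6,8-dimethoxy-2-oxo-2H-chromen-7-yl)oxy]methyl}-2,3-dimethyl-6-(propan-2-ylidene)cyclohex-3-en-1-yl]methanol | COc1cc2ccc(=O)oc2c(OC)c1OC[C@@]1(C)C(C)=CCC(=C(C)C)[C@@H]1CO | intermediate
17 | [(1S,2S,3S)-2-{[(6,8-dimethoxy-2-oxo-2H-chromen-7-yl)oxy]methyl}-2,3-dimethyl-6-(propan-2-ylidene)cyclohexyl]methanol | COc1cc2ccc(=O)oc2c(OC)c1OC[C@@]1(C)[C@@H](C)CCC(=C(C)C)[C@@H]1CO | intermediate
18 | (1S,2S,3S)-2-{[(6,8-dimethoxy-2-oxo-2H-chromen-7-yl)oxy]methyl}-2,3-dimethyl-6-(propan-2-ylidene)cyclohexane-1-carbaldehyde | COc1cc2ccc(=O)oc2c(OC)c1OC[C@@]1(C)[C@@H](C)CCC(=C(C)C)[C@@H]1C=O | intermediate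
19 | 7-{[(1S,2S,6S)-2-ethenyl-1,6-dimethyl-3-(propan-2-ylidene)cyclohexyl]methoxy}-6,8-dimethoxy-2H-chromen-2-one | COc1cc2ccc(=O)oc2c(OC)c1OC[C@@]1(C)[C@@H](C)CCC(=C(C)C)[C@@H]1C=C | intermediate
20 | 3-[(1S,2S,3S)-2-{[(6,8-dimethoxy-2-oxo-2H-chromen-7-yl)oxy]methyl}-2,3-dimethyl-6-(propan-2-ylidene)cyclohexyl]propanal | COc1cc2ccc(=O)oc2c(OC)c1OC[C@@]1(C)[C@@H](C)CCC(=C(C)C)[C@@H]1CCC=O | target

**Step count and risks**

Total step count: 12. Longest linear sequence: 9 steps (steps 1, 2, 3, 7, 8, 9, 10, 11, 12).

Steps most likely to fail: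

1. Step 7. The (Z)-substituted, fully substituted diene terminus may not reach the s-cis geometry readily, so the cycloaddition may be slow or close stepwise to a vinylcyclobutane, and the allylic aryl ether may ionise on long exposure to the Lewis acid. Fallback, setting out from 13 and 6 and returning at 16: stereocontrol would be moved from the catalyst to a covalent auxiliary on a more strongly activated dienophile. Mixed anhydride 13 would acylate (4R)-4-benzyl-1,3-oxazolidin-2-one (LiCl, Et3N, THF) to give (4R)-4-benzyl-3-(4-methylpenta-2,3-dienoyl)-1,3-oxazolidin-2-one F1. Its chelate with Me2AlCl (2.5 equiv, CH2Cl2, −78 to −40 °C) should add diene 6 endo on the face anti to the benzyl group, which is again the re face of the α-carbon, to give (4R)-4-benzyl-3-{[(1S,2R)-2-{[(6,8-dimethoxy-2-oxo-2H-chromen-7-yl)oxy]methyl}-2,3-dimethyl-6-(propan-2-ylidene)cyclohex-3-en-1-yl]carbonyl}-1,3-oxazolidin-2-one F2. NaBH4 in THF/H2O would then release alcohol 16.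

2. Step 8. Hydride may attack the ring carbonyl of the hindered imide (opening the oxazolidinone) or the coumarin lactone. Fallback, setting out from 15 and returning at 16: hydrolysis with LiOH/H2O2 (THF/H2O, 0 °C; acidification re-closes any opened coumarin) would give (1S,2R)-2-{[(6,8-dimethoxy-2-oxo-2H-chromen-7-yl)oxy]methyl}-2,3-dimethyl-6-(propan-2-ylidene)cyclohex-3-ene-1-carboxylic acid F3. Isobutyl chloroformate and N-methylmorpholine (THF, −15 °C) would convert it into the isobutyl carbonic mixed anhydride of that acid F4, which NaBH4 would reduce in the same flask to 16.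

3. Step 9. The coumarin 3,4-double bond may be saturated competitively, or the ring alkene may migrate before directed delivery. Fallback, setting out from 15 and returning at 17: the hydrogenation would be run one stage earlier with the imide carbonyl as directing group ([Ir(cod)(PCy3)(py)]PF6, H2 1 atm, CH2Cl2, 0 °C), which should deliver hydrogen to the same face and give 3-{[(1S,2S,3S)-2-{[(6,8-dimethoxy-2-oxo-2H-chromen-7-yl)oxy]methyl}-2,3-dimethyl-6-(propan-2-ylidene)cyclohexyl]carbonyl}-1,3-oxazolidin-2-one F5. Reductive cleavage with NaBH4 in THF/H2O as in step 8 would then give 17.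

**Further compounds**

F1 | step 7 | (4R)-4-benzyl-3-(4-methylpenta-2,3-dienoyl)-1,3-oxazolidin-2-one | CC(C)=C=CC(=O)N1[C@H](Cc2ccccc2)COC1=O
F2 | step 7 | (4R)-4-benzyl-3-{[(1S,2R)-2-{[(6,8-dimethoxy-2-oxo-2H-chromen-7-yl)oxy]methyl}-2,3-dimethyl-6-(propan-2-ylidene)cyclohex-3-en-1-yl]carbonyl}-1,3-oxazolidin-2-one | COc1cc2ccc(=O)oc2c(OC)c1OC[C@@]1(C)C(C)=CCC(=C(C)C)[C@@H]1C(=O)N3[C@H](Cc4ccccc4)COC3=O
F3 | step 8 | (1S,2R)-2-{[(6,8-dimethoxy-2-oxo-2H-chromen-7-yl)oxy]methyl}-2,3-dimethyl-6-(propan-2-ylidene)cyclohex-3-ene-1-carboxylic acid | COc1cc2ccc(=O)oc2c(OC)c1OC[C@@]1(C)C(C)=CCC(=C(C)C)[C@@H]1C(=O)O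
F4 | step 8 | isobutyl carbonic (1S,2R)-2-{[(6,8-dimethoxy-2-oxo-2H-chromen-7-yl)oxy]methyl}-2,3-dimethyl-6-(propan-2-ylidene)cyclohex-3-ene-1-carboxylic anhydride | COc1cc2ccc(=O)oc2c(OC)c1OC[C@@]1(C)C(C)=CCC(=C(C)C)[C@@H]1C(=O)OC(=O)OCC(C)C
F5 | step 9 | 3-{[(1S,2S,3S)-2-{[(6,8-dimethoxy-2-oxo-2H-chromen-7-yl)oxy]methyl}-2,3-dimethyl-6-(propan-2-ylidene)cyclohexyl]carbonyl}-1,3-oxazolidin-2-one | COc1cc2ccc(=O)oc2c(OC)c1OC[C@@]1(C)[C@@H](C)CCC(=C(C)C)[C@@H]1C(=O)N3CCOC3=O
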